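**Plan**

1. Retrosynthesis: the two benzylic CH2 groups next to the outer rings (the diarylmethane carbon and the bridge carbon on the 3-hydroxyphenyl ring) are re-oxidised and tied through one oxygen into a temporary pyran ring, a 1,3-diarylisochroman-1-ol. Three bonds are then cut in one operation: the 4-oxyphenyl–C1 bond, the lactone O–C(=O) bond, and the CH2–CH bond of the ethylene bridge.
2. Enabling feature: on the central ring the carbon carrying the diarylmethane CH2 (C2) lies between the phenol carbon (C3) and the carbon carrying the bridge (C1), with OMe at C5 — the orsellinate pattern. At the ester oxidation level this carbon acidifies the ortho methyl group (vinylogous enolate), captures the new alkoxide as a six-membered lactone, and then accepts the third component.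
3. Forward: ethyl orsellinate is 4-O-methylated and 2-O-benzylated. A one-pot three-component coupling (lateral lithiation, addition to 3-(benzyloxy)benzaldehyde, lactonisation, addition of 4-(benzyloxy)phenylmagnesium bromide) forms the bridge bond first, then the pyran ring, then the diaryl carbon.
4. One reductive operation (ionic hydrogenation, then hydrogenolysis) removes the pyran oxygen, the lactol OH and the three benzyl ethers.
5. Stereochemistry: the target has no stereocentre; C1 and C3 of the isochroman intermediates form without control and are erased in the last step.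

Key step: step 3

Remark (assumption): the target is achiral, so the request for a single enantiomer is met without an asymmetric step; 7, 8 and 9 are carried on as racemic mixtures of diastereomers.

**Route**

Step 1
Reactants: 1 ethyl 2,4-dihydroxy-6-methylbenzoate (ethyl orsellinate)
Product: 2 ethyl 2-hydroxy-4-methoxy-6-methylbenzoate
Conditions: MeI (1.1 equiv), K2CO3 (1.1 equiv), acetone, 56 °C
Reagents that add atoms: iodomethane, CI
Why: Williamson O-methylation should be selective for the 4-OH because the 2-OH is held in a hydrogen bond to the ester carbonyl and is much less acidic and nucleophilic (chelation-controlled mono-etherification of a β-resorcylate).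

Step 2
Reactants: 2 ethyl 2-hydroxy-4-methoxy-6-methylbenzoate
Product: 3 ethyl 2-(benzyloxy)-4-methoxy-6-methylbenzoate
Conditions: BnBr (1.3 equiv), K2CO3 (2 equiv), cat. KI, DMF, 60 °C
Reagents that add atoms: benzyl bromide, BrCc1ccccc1
Why: Williamson benzylation of the hydrogen-bonded phenol under the more forcing DMF/heat conditions should mask the acidic OH for the carbanion chemistry of step 3 with a group that leaves by hydrogenolysis at the end.

Step 3
Reactants: 3 ethyl 2-(benzyloxy)-4-methoxy-6-methylbenzoate; 4 3-(benzyloxy)benzaldehyde; 5 4-(benzyloxy)phenylmagnesium bromide (commercial 1 M solution in THF)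
Product: 8 lactol 8-(benzyloxy)-3-[3-(benzyloxy)phenyl]-1-[4-(benzyloxy)phenyl]-6-methoxy-3,4-dihydro-1H-isochromen-1-ol (racemic diastereomer mixture), via benzylic lithium species 6 (not isolated), via dihydroisocoumarin 7 (not isolated)
Conditions: LDA (1.05 equiv, commercial solution), THF, −78 °C; 4 (1.1 equiv), −78 °C → rt; 5 (2 equiv), 0 °C → rt; sat. aq. NH4Cl
Reagents that add atoms: none
Why: LDA removes a proton from the C6 methyl group, whose anion is a vinylogous ester enolate delocalised through the ring into the ortho ester (lateral lithiation), and this benzylic lithium 6 adds to the aldehyde carbon of 4, which forms the CH2–CH bond of the later ethylene bridge. The resulting lithium alkoxide closes the six-membered lactone by 6-exo-trig acyl substitution with loss of ethoxide (7), and the aryl Grignard 5 then adds once to this lactone carbonyl, so that work-up should give lactol 8 with every carbon of the target in place. The closest known reaction types are the lateral lithiation of O-protected orsellinate esters with aldehyde addition and lactonisation to 3-aryl-3,4-dihydroisocoumarins, and the single addition of aryl Grignard reagents to isochroman-1-ones to give 1-aryl lactols. The new stereocentres C3 (aldehyde addition) and C1 (hemiketal, mobile through the open hydroxy ketone) form without control, which is harmless because both become CH2 in step 4. The step needs chemoselectivity, and the substrate secures it: the ester is shielded by its two ortho substituents (OBn and CH3), so the hindered amide base deprotonates rather than adds and the benzylic anion does not condense with a second ester molecule, while the ketone tautomer of the Grignard adduct is a 2,6-disubstituted diaryl ketone that resists a second addition. A Grignard reagent is used and not an aryllithium so that the diisopropylamine in the flask is not turned back into an amide base that could open lactone 7 by E1cB elimination.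

Step 4
Reactants: 8 lactol 8-(benzyloxy)-3-[3-(benzyloxy)phenyl]-1-[4-(benzyloxy)phenyl]-6-methoxy-3,4-dihydro-1H-isochromen-1-ol
Product: 10 3-[2-(3-hydroxyphenyl)ethyl]-2-(4-hydroxybenzyl)-5-methoxyphenol (IN1159), via 1,3-diarylisochroman 9 (not isolated)
Conditions: Et3SiH (3 equiv), TFA, CH2Cl2, 0 °C; aq. NaHCO3 wash, solvent switch; then H2 (4 bar), 10% Pd/C, EtOAc–AcOH, cat. HClO4, 40 °C
Reagents that add atoms: none
Why: Ionic hydrogenation should reduce the lactol through its diaryl-stabilised cyclic oxocarbenium ion to the cyclic dibenzylic ether 9, and acid-assisted Pd-catalysed hydrogenolysis should then cleave both benzylic C–O bonds of the pyran ring and the three O-benzyl groups together, turning both stereocentres into CH2 groups.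

**Compound list**

1 | ethyl 2,4-dihydroxy-6-methylbenzoate (ethyl orsellinate) | CCOC(=O)c1c(C)cc(O)cc1O | starting material
2 | ethyl 2-hydroxy-4-methoxy-6-methylbenzoate | CCOC(=O)c1c(C)cc(OC)cc1O | intermediate
3 | ethyl 2-(benzyloxy)-4-methoxy-6-methylbenzoate | CCOC(=O)c1c(C)cc(OC)cc1OCc1ccccc1 | intermediate
4 | 3-(benzyloxy)benzaldehyde | O=Cc1cccc(OCc2ccccc2)c1 | starting material
5 | 4-(benzyloxy)phenylmagnesium bromide | Br[Mg]c1ccc(OCc2ccccc2)cc1 | starting material
6 | ethyl 2-(benzyloxy)-6-(lithiomethyl)-4-methoxybenzoate (benzylic lithium species) | [Li]Cc1cc(OC)cc(OCc2ccccc2)c1C(=O)OCC | intermediate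
7 | 8-(benzyloxy)-3-[3-(benzyloxy)phenyl]-6-methoxy-3,4-dihydro-1H-isochromen-1-one (racemic) | COc1cc2c(c(OCc3ccccc3)c1)C(=O)OC(c1cccc(OCc3ccccc3)c1)C2 | intermediate
8 | 8-(benzyloxy)-3-[3-(benzyloxy)phenyl]-1-[4-(benzyloxy)phenyl]-6-methoxy-3,4-dihydro-1H-isochromen-1-ol (racemic, both diastereomers) | COc1cc2c(c(OCc3ccccc3)c1)C(O)(c1ccc(OCc3ccccc3)cc1)OC(c1cccc(OCc3ccccc3)c1)C2 | intermediate
9 | 8-(benzyloxy)-3-[3-(benzyloxy)phenyl]-1-[4-(benzyloxy)phenyl]-6-methoxy-3,4-dihydro-1H-isochromene (racemic, cis and trans) | COc1cc2c(c(OCc3ccccc3)c1)C(c1ccc(OCc3ccccc3)cc1)OC(c1cccc(OCc3ccccc3)c1)C2 | intermediate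
10 | 3-[2-(3-hydroxyphenyl)ethyl]-2-(4-hydroxybenzyl)-5-methoxyphenol (IN1159, achiral) | COc1cc(O)c(Cc2ccc(O)cc2)c(CCc2cccc(O)c2)c1 | target

**Summary**

Total step count: 4.
Longest linear sequence: 4 steps (1 → 2 → 3 → 8 → 10).

**Steps most likely to fail**

Step 3. What may go wrong: base-induced E1cB opening of the lactone to a stilbene carboxylate while basic species are still present; self-condensation of the benzylic anion with unreacted ester; or stalling of the Grignard addition at the hindered, electron-rich lactone carbonyl. The fallback sets out from 3 and returns at 10, forming the same bridge bond by alkylation and not through a lactone. Lateral lithiation of 3 (LDA, THF, −78 °C, again via 6) and alkylation with commercial 3-(benzyloxy)benzyl bromide should give ethyl 2-(benzyloxy)-6-{2-[3-(benzyloxy)phenyl]ethyl}-4-methoxybenzoate F1. Reduction with LiAlH4 in THF should give (2-(benzyloxy)-6-{2-[3-(benzyloxy)phenyl]ethyl}-4-methoxyphenyl)methanol F2, and oxidation with MnO2 in CH2Cl2 should give 2-(benzyloxy)-6-{2-[3-(benzyloxy)phenyl]ethyl}-4-methoxybenzaldehyde F3. Addition of 5 (THF, 0 °C) should give (2-(benzyloxy)-6-{2-[3-(benzyloxy)phenyl]ethyl}-4-methoxyphenyl)[4-(benzyloxy)phenyl]methanol F4. Hydrogenolysis (H2, Pd/C, EtOAc–AcOH) of the diaryl carbinol and the three benzyl ethers should then give 10.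

Step 4. What may go wrong: the hydrogenolysis may stall at the secondary benzylic C–O bond next to the 3-oxyphenyl ring once the benzyl ethers and the diaryl C–O bond are gone, leaving a benzylic alcohol. The fallback sets out from 8 and returns at 10, replacing C–O hydrogenolysis at that carbon by elimination and alkene hydrogenation. Et3SiH in TFA/CH2Cl2 at rt (both C1–O bonds ionise, the second as a 4-alkoxybenzhydryl ether), followed by K2CO3/MeOH to free the alcohol, should give 2-{3-(benzyloxy)-2-[4-(benzyloxy)benzyl]-5-methoxyphenyl}-1-[3-(benzyloxy)phenyl]ethanol F5. Acid-catalysed dehydration (cat. TsOH, toluene, 80 °C) should give the stilbene 1-(benzyloxy)-2-[4-(benzyloxy)benzyl]-3-{(E)-2-[3-(benzyloxy)phenyl]ethenyl}-5-methoxybenzene F6. Neutral hydrogenation (H2, Pd/C, EtOAc–EtOH) should saturate the alkene and remove the three benzyl ethers to give 10.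

Step 1. What may go wrong: loss of site selectivity between the two phenols, leading to double O-methylation. The fallback sets out from 1 and returns at 2, replacing selective alkylation by exhaustive alkylation and selective dealkylation. Excess MeI with K2CO3 in DMF should give ethyl 2,4-dimethoxy-6-methylbenzoate F7, and BCl3 (CH2Cl2, −78 → 0 °C) should then remove only the methyl group ortho to the ester through the boron chelate to give 2.

**Further compounds**

F1 | step 3 | ethyl 2-(benzyloxy)-6-{2-[3-(benzyloxy)phenyl]ethyl}-4-methoxybenzoate | CCOC(=O)c1c(CCc2cccc(OCc3ccccc3)c2)cc(OC)cc1OCc1ccccc1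
F2 | step 3 | (2-(benzyloxy)-6-{2-[3-(benzyloxy)phenyl]ethyl}-4-methoxyphenyl)methanol | OCc1c(CCc2cccc(OCc3ccccc3)c2)cc(OC)cc1OCc1ccccc1
F3 | step 3 | 2-(benzyloxy)-6-{2-[3-(benzyloxy)phenyl]ethyl}-4-methoxybenzaldehyde | O=Cc1c(CCc2cccc(OCc3ccccc3)c2)cc(OC)cc1OCc1ccccc1
F4 | step 3 | (2-(benzyloxy)-6-{2-[3-(benzyloxy)phenyl]ethyl}-4-methoxyphenyl)[4-(benzyloxy)phenyl]methanol (racemic) | OC(c1ccc(OCc2ccccc2)cc1)c1c(CCc2cccc(OCc3ccccc3)c2)cc(OC)cc1OCc1ccccc1
F5 | step 4 | 2-{3-(benzyloxy)-2-[4-(benzyloxy)benzyl]-5-methoxyphenyl}-1-[3-(benzyloxy)phenyl]ethanol (racemic) | OC(Cc1cc(OC)cc(OCc2ccccc2)c1Cc1ccc(OCc2ccccc2)cc1)c1cccc(OCc2ccccc2)c1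
F6 | step 4 | 1-(benzyloxy)-2-[4-(benzyloxy)benzyl]-3-{(E)-2-[3-(benzyloxy)phenyl]ethenyl}-5-methoxybenzene | COc1cc(OCc2ccccc2)c(Cc2ccc(OCc3ccccc3)cc2)c(/C=C/c2cccc(OCc3ccccc3)c2)c1
F7 | step 1 | ethyl 2,4-dimethoxy-6-methylbenzoate | CCOC(=O)c1c(C)cc(OC)cc1OC
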